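**Strategy.** The chromone is cut at the O1–C8a aryl ether bond. In ring A the three oxygens (O1 on C8a, the C5 hydroxyl, the C7 methoxyl) sit ortho, ortho and para to the C4 carbonyl and meta to each other, so ring A can be carried as a symmetric 2,6-difluoro-4-methoxybenzoyl group in which both fluorides are activated by that carbonyl. In one operation the enolate oxygen of an aryl 1,3-diketone displaces either fluoride, which closes the pyranone ring and leaves the second fluoride at C5 as a masked hydroxyl. The precursor is the (5R)-5-silyloxy-1-(2,6-difluoro-4-methoxyphenyl)undec-10-ene-1,3-dione, assembled from an (R)-β-silyloxy methyl ketone and the aroyl chloride; the terminal alkene later becomes the enoic acid.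

Key step: step 7

Remarks. Chromone numbering is O1, C2, C3, C4, C4a, C5–C8, C8a; C1' is the side-chain carbon on C2. "salen" is the dianion of N,N'-bis(3,5-di-tert-butylsalicylidene)-1,2-cyclohexanediamine. Assumption: the (R,R) cobalt catalyst hydrolyses the (S) enantiomer of a monoalkyl oxirane faster, so that (R)-2 is recovered. This sense is assigned from memory of the reaction's usual selectivity, so configuration and enantiopurity would be checked on 2 (chiral GC) and on 5 (Mosher esters) before material is carried on; if the sense is opposite, the (S,S) catalyst is used.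

**Step 1**
Reactants: 1 rac-1,2-epoxy-7-octene
Product: 2 (R)-1,2-epoxy-7-octene
Conditions: (R,R)-(salen)Co(OAc), C38H55CoN2O4 (0.5 mol%; trivalent cobalt, made from the divalent cobalt complex C36H52CoN2O2 with AcOH in air), H2O (0.55 equiv), neat, 0 → 23 °C; vacuum distillation
Reagents that add atoms: none
Why: Hydrolytic kinetic resolution (Jacobsen): the chiral cobalt salen catalyst should hydrolyse the (S)-epoxide much faster than the (R)-epoxide, so a little more than half an equivalent of water leaves (R)-2, separable from the diol by distillation; this sets the only stereocentre of the route.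

**Step 2**
Reactants: 3 2-methyl-1,3-dithiane; 2 (R)-1,2-epoxy-7-octene
Product: 5 (2R)-1-(2-methyl-1,3-dithian-2-yl)oct-7-en-2-ol, via lithiated dithiane 4 (not isolated)
Conditions: n-BuLi, THF, −30 → 0 °C; then 2, −20 → 23 °C; H2O quench
Reagents that add atoms: none
Why: Corey–Seebach acyl-anion chemistry: the lithiated dithiane opens the monosubstituted epoxide by SN2 attack at the unhindered terminal carbon, so the C–O bond of the stereocentre is untouched and the (R) configuration is retained.

**Step 3**
Reactants: 5 (2R)-1-(2-methyl-1,3-dithian-2-yl)oct-7-en-2-ol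
Product: 6 tert-butyldimethyl{[(2R)-1-(2-methyl-1,3-dithian-2-yl)oct-7-en-2-yl]oxy}silane
Conditions: TBSOTf, 2,6-lutidine, CH2Cl2, −78 → 0 °C
Reagents that add atoms: tert-butyldimethylsilyl triflate, CC(C)(C)[Si](C)(C)OS(=O)(=O)C(F)(F)F
Why: O-Silylation of a secondary alcohol with a silyl triflate and a hindered pyridine base is fast at low temperature and leaves the dithiane, the alkene and the stereocentre alone.

**Step 4**
Reactants: 6 tert-butyldimethyl{[(2R)-1-(2-methyl-1,3-dithian-2-yl)oct-7-en-2-yl]oxy}silane
Product: 7 (4R)-4-(tert-butyldimethylsilyloxy)dec-9-en-2-one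
Conditions: MeI (10 equiv), CaCO3, MeCN/H2O 9:1, 45 °C
Reagents that add atoms: water, O
Why: Alkylative dithiane hydrolysis: S-methylation makes a sulfonium leaving group and water traps the thionium ion to give the ketone, while the carbonate keeps the medium near neutral so the silyl ether survives and the alkene, inert to MeI, is spared.

**Step 5**
Reactants: 8 2,6-difluoro-4-methoxybenzoic acid
Product: 9 2,6-difluoro-4-methoxybenzoyl chloride
Conditions: (COCl)2, DMF (cat.), CH2Cl2, 0 → 23 °C; evaporated and used crude
Reagents that add atoms: oxalyl chloride, O=C(Cl)C(Cl)=O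
Why: Acid chloride formation through the Vilsmeier-type chloroiminium catalyst is routine and mild enough for the fluoroanisole ring.

**Step 6**
Reactants: 7 (4R)-4-(tert-butyldimethylsilyloxy)dec-9-en-2-one; 9 2,6-difluoro-4-methoxybenzoyl chloride
Product: 11 (5R)-5-(tert-butyldimethylsilyloxy)-1-(2,6-difluoro-4-methoxyphenyl)undec-10-ene-1,3-dione, via lithium enolate 10 (not isolated)
Conditions: LiN(SiMe3)2 (2.1 equiv), THF, −78 °C; then 9 (1.05 equiv), −78 °C; AcOH quench at −78 °C
Reagents that add atoms: none
Why: Crossed Claisen acylation: the amide base removes a methyl proton of 7 under kinetic control, the lithium enolate attacks the acyl chloride at carbon, and the second equivalent of base turns the more acidic diketone into its chelated enolate, which blocks a second acylation; the C3 methylene of 7 is not deprotonated, so the β-silyloxy group and the stereocentre are safe.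

**Step 7**
Reactants: 11 (5R)-5-(tert-butyldimethylsilyloxy)-1-(2,6-difluoro-4-methoxyphenyl)undec-10-ene-1,3-dione
Product: 13 2-[(2R)-2-(tert-butyldimethylsilyloxy)oct-7-en-1-yl]-5-fluoro-7-methoxy-4H-chromen-4-one, via potassium enolate 12 (not isolated)
Conditions: K2CO3 (2 equiv), dry DMF, 23 → 50 °C
Reagents that add atoms: none
Why: Carbonate deprotonates the C2 methylene between the two carbonyls to give the chelated Z enolate 12, whose oxygen on C3 (the future O1) adds to the ipso carbon of one ortho C–F bond; the Meisenheimer adduct is delocalised into the aryl ketone (the future C4 carbonyl) and collapses with loss of fluoride (addition–elimination, SNAr). The closest known reaction type is the base-mediated cyclisation of 1-(2-fluoroaryl)-1,3-diketones to chromones, the oxygen analogue of the fluoroquinolone ring closure. The pyranone closes as a six-membered ring by attack of the enolate oxygen on an sp2 carbon, allowed by the Baldwin rules whether counted as 6-endo-trig (through the C4a–C8a π bond that carries the charge to the carbonyl) or 6-exo-trig, and no stereocentre is formed. The selectivity needed is O- against C-arylation and the choice of fluoride: attack through the central carbon or the aroyl oxygen would give a four-membered ring, and the two fluorides are homotopic, so only one product is possible. The methoxyl and the remaining fluorine are meta to the reacting carbon and do not retard it, and because carbonate forms only the diketone monoanion the C4 methylene is not deprotonated and the silyloxy group on C5 is not eliminated. The surviving fluoride ends up at C5, ortho to the new C4 carbonyl, ready for exchange.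

**Step 8**
Reactants: 13 2-[(2R)-2-(tert-butyldimethylsilyloxy)oct-7-en-1-yl]-5-fluoro-7-methoxy-4H-chromen-4-one
Product: 15 2-[(2R)-2-(tert-butyldimethylsilyloxy)oct-7-en-1-yl]-5-hydroxy-7-methoxy-4H-chromen-4-one, via O-aryl acetohydroxamate 14 (not isolated)
Conditions: AcNHOH (3 equiv), K2CO3 (4 equiv), DMSO, 70 °C; aq. NH4Cl work-up
Reagents that add atoms: acetohydroxamic acid, CC(=O)NO
Why: Intermolecular SNAr with a hydroxide surrogate: the hydroxamate oxygen displaces the C5 fluoride ortho to the C4 carbonyl and the O-aryl hydroxamate fragments in a Lossen-type rearrangement to the phenoxide and methyl isocyanate, so no free hydroxide that could open the pyranone is present and the phenoxide formed deactivates the ring to further substitution.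

**Step 9**
Reactants: 15 2-[(2R)-2-(tert-butyldimethylsilyloxy)oct-7-en-1-yl]-5-hydroxy-7-methoxy-4H-chromen-4-one; 16 acrylic acid (5 equiv)
Product: 17 (2E,8R)-8-(tert-butyldimethylsilyloxy)-9-(5-hydroxy-7-methoxy-4-oxo-4H-chromen-2-yl)non-2-enoic acid
Conditions: second-generation Hoveyda–Grubbs catalyst RuCl2(=CH-C6H4-2-OiPr)(H2IMes) (5 mol%), CH2Cl2, 40 °C
Reagents that add atoms: none
Why: Olefin cross-metathesis of a terminal alkene with an electron-poor acrylic partner favours the cross product and the E isomer, while the trisubstituted, electron-poor C2–C3 double bond of the chromone does not take part.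

**Step 10**
Reactants: 17 (2E,8R)-8-(tert-butyldimethylsilyloxy)-9-(5-hydroxy-7-methoxy-4-oxo-4H-chromen-2-yl)non-2-enoic acid
Product: 18 Penithochromone T
Conditions: 48% aq. HF, MeCN, 0 → 23 °C (polypropylene vessel)
Reagents that add atoms: none
Why: Acidic fluoride desilylation cleaves the Si–O bond without generating base, which avoids elimination or retro-aldol cleavage of the hydroxyl β to the chromone, so the (R) carbinol is released unchanged.

**Compound list**
1 | rac-1,2-epoxy-7-octene (2-(hex-5-en-1-yl)oxirane) | C=CCCCCC1CO1 | starting material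
2 | (R)-1,2-epoxy-7-octene | C=CCCCC[C@@H]1CO1 | intermediate
3 | 2-methyl-1,3-dithiane | CC1SCCCS1 | starting material
4 | 2-lithio-2-methyl-1,3-dithiane | [Li]C1(C)SCCCS1 | intermediate
5 | (2R)-1-(2-methyl-1,3-dithian-2-yl)oct-7-en-2-ol | CC1(C[C@H](O)CCCCC=C)SCCCS1 | intermediate
6 | tert-butyldimethyl{[(2R)-1-(2-methyl-1,3-dithian-2-yl)oct-7-en-2-yl]oxy}silane | CC1(C[C@H](O[Si](C)(C)C(C)(C)C)CCCCC=C)SCCCS1 | intermediate
7 | (4R)-4-(tert-butyldimethylsilyloxy)dec-9-en-2-one | CC(=O)C[C@H](O[Si](C)(C)C(C)(C)C)CCCCC=C | intermediate
8 | 2,6-difluoro-4-methoxybenzoic acid | COc1cc(F)c(C(=O)O)c(F)c1 | starting material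
9 | 2,6-difluoro-4-methoxybenzoyl chloride | COc1cc(F)c(C(Cl)=O)c(F)c1 | intermediate
10 | lithium (4R)-4-(tert-butyldimethylsilyloxy)deca-1,9-dien-2-olate | C=C([O-])C[C@H](O[Si](C)(C)C(C)(C)C)CCCCC=C.[Li+] | intermediate
11 | (5R)-5-(tert-butyldimethylsilyloxy)-1-(2,6-difluoro-4-methoxyphenyl)undec-10-ene-1,3-dione | COc1cc(F)c(C(=O)CC(=O)C[C@H](O[Si](C)(C)C(C)(C)C)CCCCC=C)c(F)c1 | intermediate
12 | potassium (2Z,5R)-5-(tert-butyldimethylsilyloxy)-1-(2,6-difluoro-4-methoxyphenyl)-1-oxoundeca-2,10-dien-3-olate | COc1cc(F)c(C(=O)/C=C(\[O-])C[C@H](O[Si](C)(C)C(C)(C)C)CCCCC=C)c(F)c1.[K+] | intermediate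
13 | 2-[(2R)-2-(tert-butyldimethylsilyloxy)oct-7-en-1-yl]-5-fluoro-7-methoxy-4H-chromen-4-one | COc1cc(F)c2c(=O)cc(C[C@H](O[Si](C)(C)C(C)(C)C)CCCCC=C)oc2c1 | intermediate
14 | N-({2-[(2R)-2-(tert-butyldimethylsilyloxy)oct-7-en-1-yl]-7-methoxy-4-oxo-4H-chromen-5-yl}oxy)acetamide | COc1cc(ONC(C)=O)c2c(=O)cc(C[C@H](O[Si](C)(C)C(C)(C)C)CCCCC=C)oc2c1 | intermediate
15 | 2-[(2R)-2-(tert-butyldimethylsilyloxy)oct-7-en-1-yl]-5-hydroxy-7-methoxy-4H-chromen-4-one | COc1cc(O)c2c(=O)cc(C[C@H](O[Si](C)(C)C(C)(C)C)CCCCC=C)oc2c1 | intermediate
16 | acrylic acid | C=CC(=O)O | starting material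
17 | (2E,8R)-8-(tert-butyldimethylsilyloxy)-9-(5-hydroxy-7-methoxy-4-oxo-4H-chromen-2-yl)non-2-enoic acid | COc1cc(O)c2c(=O)cc(C[C@H](O[Si](C)(C)C(C)(C)C)CCCC/C=C/C(=O)O)oc2c1 | intermediate
18 | Penithochromone T, (2E,8R)-8-hydroxy-9-(5-hydroxy-7-methoxy-4-oxo-4H-chromen-2-yl)non-2-enoic acid | COc1cc(O)c2c(=O)cc(C[C@H](O)CCCC/C=C/C(=O)O)oc2c1 | target

**Count.** Total steps: 10. Longest linear sequence: 9 steps (1 → 2 → 5 → 6 → 7 → 11 → 13 → 15 → 17 → 18); the acid chloride 9 is a one-step branch.

**Steps most likely to fail**

Step 8. In hot carbonate/DMSO the C1' methylene, vinylogous to the C4 carbonyl, may be deprotonated and the silyloxy group lost by E1cB elimination, or the hydroxamate may add at C2 and open the pyranone. The fallback sets out from 13 and comes back at 15. The C5 oxygen is brought in as an ether at low temperature: sodium 4-methoxybenzyl oxide (4-methoxybenzyl alcohol, NaH, THF, 0 °C) displaces the fluoride to give 2-[(2R)-2-(tert-butyldimethylsilyloxy)oct-7-en-1-yl]-7-methoxy-5-[(4-methoxybenzyl)oxy]-4H-chromen-4-one F1. Brief treatment with dilute TFA and anisole in CH2Cl2 at 0 °C then cleaves the benzylic ether, assisted by the peri carbonyl, and returns 15.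

Step 6. The enolate may be acylated on oxygen, proton transfer between enolate and product may scramble the enolate and let the β-silyloxy group eliminate, or the product may be acylated twice. The fallback sets out from 10 and comes back at 11. Enolate 10 is added at −78 °C to commercial 2,6-difluoro-4-methoxybenzaldehyde (COc1cc(F)c(C=O)c(F)c1), an electrophile that cannot O-acylate or react twice. This aldol addition should give (5R)-5-(tert-butyldimethylsilyloxy)-1-(2,6-difluoro-4-methoxyphenyl)-1-hydroxyundec-10-en-3-one F2 as a mixture of C1 epimers. Dess–Martin oxidation (NaHCO3, CH2Cl2) removes the extra stereocentre and delivers 11.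

Step 9. Turnover may be slow because the 5-hydroxy-4-keto unit or the carboxylic acid binds ruthenium, and the alkene may homodimerise instead. The fallback sets out from 15 and comes back at 18, attaching the two acrylate carbons by olefination. Lemieux–Johnson cleavage (OsO4 cat., NaIO4, 2,6-lutidine, dioxane/H2O) of the terminal alkene, which is far more electron-rich than the chromone C2–C3 bond, gives (6R)-6-(tert-butyldimethylsilyloxy)-7-(5-hydroxy-7-methoxy-4-oxo-4H-chromen-2-yl)heptanal F3. Wittig reaction with the stabilised ylide Ph3P=CHCO2tBu gives tert-butyl (2E,8R)-8-(tert-butyldimethylsilyloxy)-9-(5-hydroxy-7-methoxy-4-oxo-4H-chromen-2-yl)non-2-enoate F4. TFA in CH2Cl2 followed by water cleaves both the tert-butyl ester and the silyl ether to give 18.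

**Further compounds**
F1 | step 8 | 2-[(2R)-2-(tert-butyldimethylsilyloxy)oct-7-en-1-yl]-7-methoxy-5-[(4-methoxybenzyl)oxy]-4H-chromen-4-one | COc1cc(OCc3ccc(OC)cc3)c2c(=O)cc(C[C@H](O[Si](C)(C)C(C)(C)C)CCCCC=C)oc2c1
F2 | step 6 | (5R)-5-(tert-butyldimethylsilyloxy)-1-(2,6-difluoro-4-methoxyphenyl)-1-hydroxyundec-10-en-3-one | COc1cc(F)c(C(O)CC(=O)C[C@H](O[Si](C)(C)C(C)(C)C)CCCCC=C)c(F)c1
F3 | step 9 | (6R)-6-(tert-butyldimethylsilyloxy)-7-(5-hydroxy-7-methoxy-4-oxo-4H-chromen-2-yl)heptanal | COc1cc(O)c2c(=O)cc(C[C@H](O[Si](C)(C)C(C)(C)C)CCCCC=O)oc2c1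
F4 | step 9 | tert-butyl (2E,8R)-8-(tert-butyldimethylsilyloxy)-9-(5-hydroxy-7-methoxy-4-oxo-4H-chromen-2-yl)non-2-enoate | COc1cc(O)c2c(=O)cc(C[C@H](O[Si](C)(C)C(C)(C)C)CCCC/C=C/C(=O)OC(C)(C)C)oc2c1
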